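(The earlier runs and the new flask were generated by integration with constants of no real substance; noise was put on by code.)

Slowness tempts one to ask how fast side product forms, but in a flask left for 10 h the better question may be what the charges allow at the end.

the same everywhere: free catalyst 30 mM

|  | substrate | partner | remark | time |
|---|---|---|---|---|
| west | 0.80 M | 0.51 M | run made earlier |  |
| south-east | 0.80 M | 1.1 M | run made earlier |  |
| east | 1.6 M | 0.76 M | run made earlier |  |
| flask | 0.80 M | 0.760 M |  | 10 h |

- west (time / h: side product / %, target / %, substrate / %): 0.833: 37.7, 44.5, 7.0; 2.50: 58.3, 34.3, 1.1; 5.00: 68.3, 30.1, 0.1; 8.00: 70.6, 29.5, 0; 10.0: 74.7, 27.4, 1.3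
- south-east (time / h: side product / %, target / %, substrate / %): 0.833: 5.2, 94.2, 0.8; 2.50: 3.2, 95.8, 0; 5.00: 5.0, 95.6, 1.0; 8.00: 4.8, 96.5, 0; 10.0: 4.7, 96.3, 0.3
- east (time / h: side product / %, target / %, substrate / %): 0.833: 58.0, 17.7, 8.9; 1.50: 70.1, 10.5, 6.6; 3.00: 81.5, 4.7, 5.1; 5.00: 88.3, 4.8, 5.8; 10.0: 94.7, 0, 2.3

(standard deviation of a reading: 1 percentage point)

- percentages count the substrate that a species holds: one side product counts as two

1. share of side product in side product plus target at 12 s
2. share of side product in side product plus target at 10 min
3. share of side product in side product plus target at 10 h

*What does one side product hold?* Two substrates and one partner. At the end of the east run, side product reads 94.7 % and target 0 %, and twice the partner charge, as a fraction of the substrate charge, is 95.0 %.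

*What does that demand of this flask?* Partner falls short of substrate by 5.00 % of the substrate charge. A target uses one partner per substrate, a side product one per two. So if both charges are used up and the substrate sits in those two products, side product must hold twice the gap, 10.0 %; I call this the balance floor.

*Does west obey?* Its floor is 72.5 %, and its share reads 73.2 % at 10.0 h. It read 69.4 % at 5.00 h, less than that floor, so in the west run the floor is a value for the end and not for the middle of the run.

*And south-east, which has no gap?* Side product still reads 4.7 % there, so a race runs beside the balance, and where the substrate ends in the two products, partner left over adds to side product, which makes the floor a lower bound. That reading is less than this flask's floor, but south-east had more partner, so the race may run higher in this flask. I commit to 10.0 % at 10 h; the floor says nothing about the earlier times.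

The forecast gives 0.1 %, 1.8 % and 14 %, on the ground that “Final west and east compositions fit each side product consuming two substrates and one partner”.

The flask gives 0.599 %, 6.80 % and 10.0 %, and the forecast held within its margins.

    free catalyst + open intermediate ⇌ catalyst intermediate (K = 12.0 M⁻¹, k = 0.920 M⁻¹ s⁻¹)
    partner + catalyst intermediate → free catalyst + target (k = 1.10 M⁻¹ s⁻¹)
    substrate + target → side product (k = 0.00140 M⁻¹ s⁻¹)
    substrate + free catalyst ⇌ free catalyst + open intermediate (K = 1.20, k = 3.20 M⁻¹ s⁻¹)

The half-life of target by the side path alone, at the charged concentrations, is 0.17 h, shorter than 10 h. The floor of 10.0 % stands beside 10.0 %, with substrate at 0 % and partner at 0 % of their charges and open intermediate at 0 % of the substrate charged, which is the condition the floor assumed.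

In the neighbour flask with 0.30 M of partner, the floor comes to 125 %, more than the whole charge, so partner caps side product at twice its fraction, 75.0 %. That neighbour flask ends with side product at 74.6 % and a share of 99.7 %, with partner, the limiting reagent there, at 0 %.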